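## Structural features

Agrimol C (17) is a trimeric acylphloroglucinol. A central 2,4,6-trihydroxybutyrophenone ring (ring A) carries two methylene bridges at C3 and C5, and each bridge ends at C1' of one of two identical outer rings (rings B and C). Each outer ring has hydroxyls at C2' and C6' on either side of the bridge carbon, a methyl at C3', a methoxyl at C4' and a butyryl group at C5'. All eighteen aromatic carbons are substituted, and the molecule has no stereocentre, so nothing has to be set or guarded against epimerisation. The fragile parts are the seven free phenols (sensitive to air and oxidants, most of all as phenoxides) and the two diarylmethane bridges, which join phloroglucinol-type rings and can open and re-close under base through ortho-quinone methides. The real difficulty is regiochemical: on each outer ring exactly one of three oxygens is a methyl ether and it must lie between the methyl and the ketone, and each bridge must form at one defined carbon of each partner. The C6' oxygen is ortho to the C5' ketone, and the other position ortho to that ketone, C4', already carries the methoxyl. In the 6'-deoxy compound C6'–H is therefore the only C–H bond that the ketone can reach through a five-membered chelate, and the key step uses this; removing that oxygen also leaves each outer ring as a mono-phenol with one nucleophilic carbon.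

## Logic of the disconnections

17 to 16. The five ester C–O bonds joining acetyl groups to the oxygens at C2, C4, C6, C2' and C2'' are cut. The free polyphenol cannot meet an oxidant, so the last skeletal event must run on an acylated compound and the acyl groups must leave afterwards in one operation. The skeleton does not change, but the target is reached from an air-stable, chromatographable compound. The forward step must cleave five hindered aryl esters without giving the bridges time to open under base: cold, brief, oxygen-free methanolysis and an acidic quench.

16 to 14, through 15. The C6'–O and C6''–O bonds are cut. Each of these oxygens is ortho to a ketone whose other ortho position is blocked by the methoxyl. This turns each outer ring from a trioxygenated into a dioxygenated ring with a single activated carbon. The forward step is a twofold chelation-controlled C–H oxygenation that must spare two diarylmethane CH2 groups, two aryl methyls and three α-keto CH2 groups. The acetate array is kept because it makes every ring electron-poor and leaves C6'–H and C6''–H as the only aromatic C–H bonds. Two refinements are made: an anhydride co-solvent traps each new oxygen as its trifluoroacetate (15) until work-up, and any acetyl migration or exchange is harmless because the next step removes all acyl groups.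

14 to 13. The five acetyl–oxygen bonds are cut, leading back to the free pentaphenol in which the bridges are made. The forward step must acylate completely, including the hydrogen-bonded hydroxyls beside the ring A ketone, since a single free phenol would not survive the oxidant.

13 to 7 and 10, through 11 and 12. The two bonds from the bridge carbons to C3 and C5 of ring A are cut. Ring A is the strongest carbon nucleophile in the molecule and has two equivalent free positions, while each outer ring can carry the one-carbon electrophile because it has only one activated carbon and so cannot act as a second acceptor. The gain is full convergence: two identical outer units and one central unit. The forward step must drive the alkylation to the bis stage and keep the transient 11 at low concentration.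

7 to 6. The C5–CH2 bond of the aminomethyl group is cut. The one-carbon unit is placed on the outer ring and not on ring A, because ring A would oligomerise with a one-carbon electrophile. The forward step needs aminomethylation on carbon ortho to the hydroxyl and not α to the ketone.

6 to 3, through 5 and 4. The O–CH3 bond and a temporary O–benzyl bond are cut. In 3 the two hydroxyls differ sharply: one is hydrogen-bonded to the ketone and the other is not. This fixes the methyl ether ortho to the ketone without relying on para-acylation of a monomethyl ether, which would have to compete with chelation-favoured acylation ortho to the hydroxyl. The cost is one protection and one deprotection; the demand is clean discrimination of the two hydroxyls in the first alkylation.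

3 to 1 and 2. The aryl–acyl bond is cut. C4 and C6 of 1 are equivalent and C5 is meta to both oxygens, so only one C-acyl product can form.

10 to 8 and 9. The aryl–acyl bond is cut. The three ring positions of 8 are equivalent, and the forward step only has to stop at monoacylation.

## Other disconnections considered

Alternative 1: The cut runs through both outer rings at C1'–C6' and C2'–C3' (C5'–C6' is broken and re-made on the way). Ring A becomes a template, the tribenzyl ether A1 with two CH2–C≡C–OSi(iPr)3 arms, and each outer ring is completed by one molecule of the cyclobutenone A2.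
- Forward key step: A1 is heated with two or more equivalents of A2 (Danheiser benzannulation). A2 opens in a four-electron electrocyclic step, its ring-opened form adds [2+2] to the ynol silyl ether, and a second four-electron opening, six-electron closure and tautomerisation should give the bis-phenol A3.
- In its favour: every outer-ring substituent is placed by connectivity. The silyloxy carbon becomes C2' and the former carbonyl carbon becomes C6', so the two oxygens arrive differentiated, and the methyl and methoxyl come with A2. No oxidant meets an electron-rich ring, and the bridges exist before the rings.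
- Against it here: A3 lacks all three butyryl groups. Three Friedel–Crafts acylations (C5', C5'' and C1 of ring A) must follow on a substrate full of acid-labile benzyl and silyl ethers, then desilylation and hydrogenolysis. Neither A1 nor A2 is a catalogue compound, the propargylic arms of A1 can isomerise to allenes, and the cascade must run twice on one molecule.
- Comparison: structurally A3 is further from 17 than 16 is, since 16 already holds every carbon and oxygen of 17. Mechanistically the alternative is the better on regiochemical predictability, because it need not choose between C–H bonds, and the better in delivering the C2' and C6' oxygens differentiated. In step economy the chosen plan is ahead: one step follows its key step, against several here, and it starts from commodity phenols.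

Alternative 2: The cut is the C1–C2 bond of ring A, which unfolds that ring into the open-chain triketo ester A4 carrying both arylmethyl groups at C2 and C4, the outer rings fully oxygenated with their hydroxyls as benzyl ethers.
- Forward key step: base would form the enolate at the C6 methylene of A4, which attacks the ester carbonyl (Claisen condensation of the Dieckmann type, six-membered closure with loss of methoxide). Enolisation of the cyclised product gives ring A in A5.
- In its favour: the closure mirrors the biogenesis of acylphloroglucinols and makes ring A with its butyryl group and both bridges in place. Each bridge is made earlier by C-alkylation of a 1,3-dicarbonyl carbon, so the mono/bis question of step 6 and any redistribution of bridges do not arise. No C–H oxidation is needed.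
- Against it here: A4 is a sensitive poly-β-carbonyl compound, a mixture of diastereomers and enol forms that is prone to retro-Claisen cleavage and needs polyanion chemistry to assemble. Its cyclisation can take other courses (aldol closure of C2 onto the C7 carbonyl, lactonisation), and the substituents at C2 and C4 slow the desired one. A5 still needs two butyrylations at C5' and C5'' next to a free acylphloroglucinol, and four hydrogenolyses.
- Comparison: structurally the plans are equal for ring A, which both deliver complete, but A5 lacks eight carbons of 17 where 16 lacks none. Mechanistically the alternative is the better in needing neither a transition metal nor an oxidant, while its choice between cyclisation modes is as open as the site selectivity of step 8. In step economy the chosen plan is shorter before and after the key step.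

Alternative 3: Each outer ring is cut at C3'–C4' and C5'–C6'. Ring A, as a tribenzyl ether without its butyryl group, carries two 2-silyloxycyclohexa-1,3-diene units (A6), and the C4'–C5' fragment with methoxyl and butyryl comes from the alkynone A7.
- Forward key step: A6 and two equivalents of A7 would undergo Diels–Alder addition, and the bridged adducts would lose their saturated two-carbon bridge by retro-Diels–Alder reaction (Alder–Rickert aromatisation). After desilylation this gives A8.
- In its favour: the outer rings arrive complete, ketone and methoxyl included, in one operation. The polarities match, since the silyl enol ether terminus C3' is the nucleophilic end and bonds to the methoxy-bearing β-carbon of A7. The C2' and C6' oxygens are differentiated as hydroxyl and benzyl ether, and the extrusion makes aromatisation irreversible.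
- Against it here: both diene termini are fully substituted and A7 is a donor-substituted, push–pull alkyne, so the cycloaddition should be slow. A hot extrusion must follow, twice in one molecule, on hydrolytically labile silyl enol ethers. Making A6 requires regiocontrolled O-benzylation and kinetic dienolisation on both arms. A8 still lacks the ring A butyryl group, whose introduction competes with O-acylation of the free C2' and C2'' hydroxyls, and five benzyl ethers must be removed.
- Comparison: structurally A8 is only four carbons short of 17 and nearly the equal of 16. Mechanistically the alternative is the better in building the C4'–C5' pattern with no regiochemical doubt and no oxidant, but the worse in the reactivity it asks of a hindered diene. In step economy the chosen plan is ahead, because its building blocks are bought or made in one to three steps and one step follows the key step.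

Key step: step 8

Remark: comparing 14 and 16 atom by atom with 17 shows no discrepancy, so their structures are used unchanged; outer-ring atoms are numbered C1' (bridge carbon) to C6', and since 17 has no stereocentre all SMILES are complete without stereodescriptors.

## Route

Step 1
Reactants: 1 2-methylresorcinol; 2 butyric acid
Product: 3 1-(2,4-dihydroxy-3-methylphenyl)butan-1-one
Conditions: ZnCl2 (1.5 equiv), 2 (neat, excess), 140 °C; then 1 M HCl
Reagents that add atoms: none
Why: Nencki reaction (Friedel–Crafts acylation with a carboxylic acid and ZnCl2); C4 and C6 of 1 are equivalent, each ortho to one hydroxyl and para to the other, so one C-acyl product is possible, and the ortho-hydroxy ketone is held as a zinc chelate that discourages a second acylation.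

Step 2
Reactants: 3 1-(2,4-dihydroxy-3-methylphenyl)butan-1-one
Product: 5 1-[4-(benzyloxy)-2-methoxy-3-methylphenyl]butan-1-one, via chelated benzyl ether 4 (not isolated)
Conditions: BnBr (1.0 equiv), K2CO3, DMF, rt; then MeI, 60 °C
Reagents that add atoms: benzyl bromide, BrCc1ccccc1; iodomethane, CI
Why: Two Williamson etherifications in sequence; the C4 hydroxyl (para to the carbonyl, more acidic, not hydrogen-bonded) should be benzylated at room temperature while the C2 hydroxyl stays locked to the ketone, and that chelated hydroxyl is then methylated only on heating, which fixes the methoxyl ortho to the butyryl group.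

Step 3
Reactants: 5 1-[4-(benzyloxy)-2-methoxy-3-methylphenyl]butan-1-one
Product: 6 1-(4-hydroxy-2-methoxy-3-methylphenyl)butan-1-one
Conditions: H2 (1 atm), 10% Pd/C, EtOAc, rt
Reagents that add atoms: none
Why: Hydrogenolysis of a benzyl aryl ether; the methyl ether is inert and the electron-rich, ortho-substituted aryl ketone should not be reduced at atmospheric pressure in a neutral solvent.

Step 4
Reactants: 6 1-(4-hydroxy-2-methoxy-3-methylphenyl)butan-1-one
Product: 7 1-{5-[(dimethylamino)methyl]-4-hydroxy-2-methoxy-3-methylphenyl}butan-1-one
Conditions: 37% aq. HCHO, 40% aq. Me2NH, EtOH, reflux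
Reagents that add atoms: formaldehyde, C=O; dimethylamine, CNC
Why: Phenolic Mannich reaction; under amine-basic conditions the phenol reacts at C5, its only free activated carbon (ortho to the hydroxyl, para to the methoxyl), C6 is meta to both oxygens, and aminomethylation α to the ketone needs acid catalysis and is not expected.

Step 5
Reactants: 8 phloroglucinol; 9 butyryl chloride
Product: 10 1-(2,4,6-trihydroxyphenyl)butan-1-one
Conditions: AlCl3 (4 equiv), PhNO2, rt to 65 °C; then ice, 2 M HCl
Reagents that add atoms: none
Why: Friedel–Crafts acylation; the three ring positions of 8 are equivalent, and the first acyl group, held as an aluminium chelate, deactivates the ring so that one equivalent of 9 should stop at monoacylation.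

Step 6
Reactants: 7 1-{5-[(dimethylamino)methyl]-4-hydroxy-2-methoxy-3-methylphenyl}butan-1-one (2.2 equiv); 10 1-(2,4,6-trihydroxyphenyl)butan-1-one
Product: 13 1-{3,5-bis[(5-butanoyl-2-hydroxy-4-methoxy-3-methylphenyl)methyl]-2,4,6-trihydroxyphenyl}butan-1-one, via quinone methide 11 (not isolated), via mono-bridged phenol 12 (not isolated)
Conditions: 1,4-dioxane, 100 °C, Ar stream
Reagents that add atoms: none
Why: Mannich-base alkylation; the acidic 10 protonates the amine of 7, loss of Me2NH (assisted by the methoxyl para to the benzylic carbon) releases the ortho-quinone methide 11, and conjugate addition of the phloroglucinol carbon of 10 and then of 12 gives C-alkylation at C3 and C5; the outer ring has no second nucleophilic carbon, so it cannot be alkylated itself, and its mono-phenol character makes bridge redistribution unlikely.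

Step 7
Reactants: 13 1-{3,5-bis[(5-butanoyl-2-hydroxy-4-methoxy-3-methylphenyl)methyl]-2,4,6-trihydroxyphenyl}butan-1-one
Product: 14 6',6''-dideoxy-Agrimol C pentaacetate
Conditions: Ac2O, pyridine, DMAP (cat.), rt to 40 °C
Reagents that add atoms: acetic anhydride, CC(=O)OC(C)=O
Why: Nucleophile-catalysed O-acetylation; DMAP should overcome the hindrance and hydrogen bonding of phenols flanked by two substituents, and the five acetates make every ring electron-poor for the oxidation.

Step 8
Reactants: 14 6',6''-dideoxy-Agrimol C pentaacetate
Product: 16 Agrimol C 2,4,6,2',2''-pentaacetate with free C6' and C6'' hydroxyls, via bis(trifluoroacetate) 15 (not isolated)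
Conditions: Pd(OAc)2 (20 mol%), PhI(OCOCF3)2 (3 equiv), TFA–TFAA (9:1), 50 °C; then aq. NaHCO3, THF, 0 °C
Reagents that add atoms: [bis(trifluoroacetoxy)iodo]benzene, O=C(OI(OC(=O)C(F)(F)F)c1ccccc1)C(F)(F)F; trifluoroacetic acid, OC(=O)C(F)(F)F (the transferred trifluoroacetate oxygen may come from either)
Why: This is ketone-directed ortho C–H oxygenation, a known reaction of aryl alkyl ketones under palladium catalysis with trivalent iodine or persulfate oxidants in TFA. In TFA the catalyst is present as electrophilic Pd(OCOCF3)2; the C5' carbonyl oxygen binds divalent palladium and delivers it to C6'–H, which is cleaved by concerted metalation–deprotonation with trifluoroacetate as internal base to give a five-membered palladacycle (Pd, O, carbonyl C, C5', C6'). PhI(OCOCF3)2 oxidises this to tetravalent palladium, and C–O reductive elimination releases the aryl trifluoroacetate and returns divalent palladium; the same cycle runs independently on the second outer ring, so 15 should form. No ring is closed and no stereocentre is created. The step needs site selectivity for C6'–H and C6''–H over the two diarylmethane CH2 groups, the C3' methyls and the three α-keto CH2 groups. The substrate secures this: the two targeted bonds are the only aromatic C–H bonds of 14, the C4' methoxyl blocks the other ortho site of each directing ketone, the ring A ketone has no ortho hydrogen, and any benzylic C–H would need a seven-membered palladacycle. The five acetates keep all rings too electron-poor for direct arene or benzylic oxidation, and TFAA keeps each new oxygen acylated until the cold bicarbonate work-up, which should hydrolyse only the far more labile trifluoroacetates to give 16. Acetyl migration or exchange at this stage would be inconsequential because step 9 removes every acyl group.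

Step 9
Reactants: 16 Agrimol C 2,4,6,2',2''-pentaacetate with free C6' and C6'' hydroxyls
Product: 17 Agrimol C
Conditions: K2CO3 (6 equiv), MeOH–THF, 0 °C, Ar; then 1 M HCl
Reagents that add atoms: none
Why: Base-mediated transesterification (methanolysis) of aryl acetates; the acyl-substituted phenoxides are good leaving groups, so cleavage should be fast at 0 °C, while methyl ethers and ketones are untouched and the cold, oxygen-free, briefly basic medium limits bridge opening and oxidation.

## Compound list

1 | 2-methylresorcinol | Cc1c(O)cccc1O | starting material
2 | butyric acid | CCCC(=O)O | starting material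
3 | 1-(2,4-dihydroxy-3-methylphenyl)butan-1-one | CCCC(=O)c1ccc(O)c(C)c1O | intermediate
4 | 1-[4-(benzyloxy)-2-hydroxy-3-methylphenyl]butan-1-one (not isolated) | CCCC(=O)c1ccc(OCc2ccccc2)c(C)c1O | intermediate
5 | 1-[4-(benzyloxy)-2-methoxy-3-methylphenyl]butan-1-one | CCCC(=O)c1ccc(OCc2ccccc2)c(C)c1OC | intermediate
6 | 1-(4-hydroxy-2-methoxy-3-methylphenyl)butan-1-one | CCCC(=O)c1ccc(O)c(C)c1OC | intermediate
7 | 1-{5-[(dimethylamino)methyl]-4-hydroxy-2-methoxy-3-methylphenyl}butan-1-one | CCCC(=O)c1cc(CN(C)C)c(O)c(C)c1OC | intermediate
8 | phloroglucinol | Oc1cc(O)cc(O)c1 | starting material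
9 | butyryl chloride | CCCC(=O)Cl | starting material
10 | 1-(2,4,6-trihydroxyphenyl)butan-1-one | CCCC(=O)c1c(O)cc(O)cc1O | intermediate
11 | 4-butanoyl-3-methoxy-2-methyl-6-methylidenecyclohexa-2,4-dien-1-one, ortho-quinone methide (not isolated) | CCCC(=O)C1=CC(=C)C(=O)C(C)=C1OC | intermediate
12 | 1-{3-[(5-butanoyl-2-hydroxy-4-methoxy-3-methylphenyl)methyl]-2,4,6-trihydroxyphenyl}butan-1-one (not isolated) | CCCC(=O)c1c(O)cc(O)c(Cc2cc(C(=O)CCC)c(OC)c(C)c2O)c1O | intermediate
13 | 1-{3,5-bis[(5-butanoyl-2-hydroxy-4-methoxy-3-methylphenyl)methyl]-2,4,6-trihydroxyphenyl}butan-1-one (6',6''-dideoxy-Agrimol C) | CCCC(=O)c1c(O)c(Cc2cc(C(=O)CCC)c(OC)c(C)c2O)c(O)c(Cc2cc(C(=O)CCC)c(OC)c(C)c2O)c1O | intermediate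
14 | 6',6''-dideoxy-Agrimol C pentaacetate: 1-{2,4,6-triacetoxy-3,5-bis[(2-acetoxy-5-butanoyl-4-methoxy-3-methylphenyl)methyl]phenyl}butan-1-one | CCCC(=O)c1c(OC(C)=O)c(Cc2cc(C(=O)CCC)c(OC)c(C)c2OC(C)=O)c(OC(C)=O)c(Cc2cc(C(=O)CCC)c(OC)c(C)c2OC(C)=O)c1OC(C)=O | intermediate
15 | Agrimol C 2,4,6,2',2''-pentaacetate 6',6''-bis(trifluoroacetate) (not isolated) | CCCC(=O)c1c(OC(C)=O)c(Cc2c(OC(=O)C(F)(F)F)c(C(=O)CCC)c(OC)c(C)c2OC(C)=O)c(OC(C)=O)c(Cc2c(OC(=O)C(F)(F)F)c(C(=O)CCC)c(OC)c(C)c2OC(C)=O)c1OC(C)=O | intermediate
16 | Agrimol C 2,4,6,2',2''-pentaacetate with free C6' and C6'' hydroxyls | CCCC(=O)c1c(OC(C)=O)c(Cc2c(O)c(C(=O)CCC)c(OC)c(C)c2OC(C)=O)c(OC(C)=O)c(Cc2c(O)c(C(=O)CCC)c(OC)c(C)c2OC(C)=O)c1OC(C)=O | intermediate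
17 | Agrimol C: 1-{3,5-bis[(5-butanoyl-2,6-dihydroxy-4-methoxy-3-methylphenyl)methyl]-2,4,6-trihydroxyphenyl}butan-1-one | CCCC(=O)c1c(O)c(Cc2c(O)c(C)c(OC)c(C(=O)CCC)c2O)c(O)c(Cc2c(O)c(C)c(OC)c(C(=O)CCC)c2O)c1O | target

## Step count and least certain steps

Total step count: 9. Longest linear sequence: 8 steps (1 → 3 → 5 → 6 → 7 → 13 → 14 → 16 → 17); step 5 is a one-step side branch.

Step 8 (key step).
- What may go wrong: slow C–H cleavage at a position flanked by the ketone and the bridge, so that only one ring reacts; competing α-oxygenation of the three ketones by the trivalent iodine reagent; oxidation at the doubly benzylic bridges; acid-induced loss of an acetyl group followed by oxidative degradation of the freed phenol.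
- Fallback, setting out from 6 and rejoining the route at 17: the oxygenation is moved to the monomer, where the C–H is unhindered and no bridge is present. 6 is acetylated (Ac2O, pyridine) to 4-butanoyl-3-methoxy-2-methylphenyl acetate F1. The same Pd(OAc)2/PhI(OCOCF3)2 oxygenation in TFA–TFAA gives 5-acetoxy-2-butanoyl-3-methoxy-4-methylphenyl trifluoroacetate F2, which K2CO3 in MeOH converts into 1-(4,6-dihydroxy-2-methoxy-3-methylphenyl)butan-1-one F3. A phenolic Mannich reaction at its only free carbon gives 1-{5-[(dimethylamino)methyl]-4,6-dihydroxy-2-methoxy-3-methylphenyl}butan-1-one F4. Warming F4 with 10 in dioxane releases the ortho-quinone methide 4-butanoyl-5-hydroxy-3-methoxy-2-methyl-6-methylidenecyclohexa-2,4-dien-1-one F5 and alkylates 10, first to 1-{3-[(5-butanoyl-2,6-dihydroxy-4-methoxy-3-methylphenyl)methyl]-2,4,6-trihydroxyphenyl}butan-1-one F6 and then to 17. This gives up the late-stage oxidation and brings back bridge formation between two phloroglucinol-type rings, but every operation in it is classical.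

Step 6.
- What may go wrong: the second alkylation stalls and mono- and bis-bridged material co-exist; the quinone methide self-condenses when it is generated faster than it is trapped; some O-alkylation occurs.
- Fallback, setting out from 7 and 10 and rejoining at 13: the leaving group is activated first, so that the electrophile is released by base at low temperature and not by heat. 7 is quaternised with MeI in acetone to 1-(5-butanoyl-2-hydroxy-4-methoxy-3-methylphenyl)-N,N,N-trimethylmethanaminium iodide F7. With K2CO3 in DMF at 0 °C to rt the phenoxide of F7 loses trimethylamine to give 11, which is trapped by the phenoxide of 10 through 12 to 13.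

Step 9.
- What may go wrong: base-induced opening of the methylene bridges (retro-Michael cleavage to an ortho-quinone methide and recombination in a crossed sense) once both partners are phloroglucinol-type phenoxides; air oxidation of the polyphenoxide.
- Fallback, setting out from 13 and rejoining at 17: the protecting group is changed so that the final unmasking is reductive and never basic. 13 is converted with 2,2,2-trichloroethyl chloroformate, pyridine and DMAP into 6',6''-dideoxy-Agrimol C pentakis(2,2,2-trichloroethyl carbonate) F8. The oxygenation of step 8 gives the pentacarbonate 6',6''-bis(trifluoroacetate) F9 and, after bicarbonate work-up, Agrimol C 2,4,6,2',2''-pentakis(2,2,2-trichloroethyl carbonate) F10. Zn dust in AcOH–THF at rt then removes all five carbonates to give 17.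

Step 4.
- What may go wrong: sluggish aminomethylation because the para-acyl group lowers the nucleophilicity of the phenol; competing aminomethylation α to the ketone; condensation of two phenol units through one carbon.
- Fallback, setting out from 6 and rejoining at 13, bypassing 7: 6 is hydroxymethylated as its fully ionised phenoxide with aqueous formaldehyde and NaOH at rt (Lederer–Manasse reaction) to 1-[4-hydroxy-5-(hydroxymethyl)-2-methoxy-3-methylphenyl]butan-1-one F11. Two equivalents of F11 are then joined to 10 by acid-catalysed Friedel–Crafts benzylation (TsOH cat., dioxane, 50 °C), the para-methoxyl stabilising the benzylic cation, through 12 to 13.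

## Further compounds

F1 | step 8 | 4-butanoyl-3-methoxy-2-methylphenyl acetate | CCCC(=O)c1ccc(OC(C)=O)c(C)c1OC
F2 | step 8 | 5-acetoxy-2-butanoyl-3-methoxy-4-methylphenyl trifluoroacetate | CCCC(=O)c1c(OC(=O)C(F)(F)F)cc(OC(C)=O)c(C)c1OC
F3 | step 8 | 1-(4,6-dihydroxy-2-methoxy-3-methylphenyl)butan-1-one | CCCC(=O)c1c(O)cc(O)c(C)c1OC
F4 | step 8 | 1-{5-[(dimethylamino)methyl]-4,6-dihydroxy-2-methoxy-3-methylphenyl}butan-1-one | CCCC(=O)c1c(O)c(CN(C)C)c(O)c(C)c1OC
F5 | step 8 | 4-butanoyl-5-hydroxy-3-methoxy-2-methyl-6-methylidenecyclohexa-2,4-dien-1-one | CCCC(=O)C1=C(O)C(=C)C(=O)C(C)=C1OC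
F6 | step 8 | 1-{3-[(5-butanoyl-2,6-dihydroxy-4-methoxy-3-methylphenyl)methyl]-2,4,6-trihydroxyphenyl}butan-1-one | CCCC(=O)c1c(O)cc(O)c(Cc2c(O)c(C)c(OC)c(C(=O)CCC)c2O)c1O
F7 | step 6 | 1-(5-butanoyl-2-hydroxy-4-methoxy-3-methylphenyl)-N,N,N-trimethylmethanaminium iodide | CCCC(=O)c1cc(C[N+](C)(C)C)c(O)c(C)c1OC.[I-]
F8 | step 9 | 6',6''-dideoxy-Agrimol C pentakis(2,2,2-trichloroethyl carbonate) | CCCC(=O)c1c(OC(=O)OCC(Cl)(Cl)Cl)c(Cc2cc(C(=O)CCC)c(OC)c(C)c2OC(=O)OCC(Cl)(Cl)Cl)c(OC(=O)OCC(Cl)(Cl)Cl)c(Cc2cc(C(=O)CCC)c(OC)c(C)c2OC(=O)OCC(Cl)(Cl)Cl)c1OC(=O)OCC(Cl)(Cl)Cl
F9 | step 9 | Agrimol C 2,4,6,2',2''-pentakis(2,2,2-trichloroethyl carbonate) 6',6''-bis(trifluoroacetate) | CCCC(=O)c1c(OC(=O)OCC(Cl)(Cl)Cl)c(Cc2c(OC(=O)C(F)(F)F)c(C(=O)CCC)c(OC)c(C)c2OC(=O)OCC(Cl)(Cl)Cl)c(OC(=O)OCC(Cl)(Cl)Cl)c(Cc2c(OC(=O)C(F)(F)F)c(C(=O)CCC)c(OC)c(C)c2OC(=O)OCC(Cl)(Cl)Cl)c1OC(=O)OCC(Cl)(Cl)Cl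
F10 | step 9 | Agrimol C 2,4,6,2',2''-pentakis(2,2,2-trichloroethyl carbonate) with free C6' and C6'' hydroxyls | CCCC(=O)c1c(OC(=O)OCC(Cl)(Cl)Cl)c(Cc2c(O)c(C(=O)CCC)c(OC)c(C)c2OC(=O)OCC(Cl)(Cl)Cl)c(OC(=O)OCC(Cl)(Cl)Cl)c(Cc2c(O)c(C(=O)CCC)c(OC)c(C)c2OC(=O)OCC(Cl)(Cl)Cl)c1OC(=O)OCC(Cl)(Cl)Cl
F11 | step 4 | 1-[4-hydroxy-5-(hydroxymethyl)-2-methoxy-3-methylphenyl]butan-1-one | CCCC(=O)c1cc(CO)c(O)c(C)c1OC
A1 | alternative 1 | 1,3,5-tris(benzyloxy)-2,4-bis[3-(triisopropylsilyloxy)prop-2-yn-1-yl]benzene | c1(OCc2ccccc2)cc(OCc2ccccc2)c(CC#CO[Si](C(C)C)(C(C)C)C(C)C)c(OCc2ccccc2)c1CC#CO[Si](C(C)C)(C(C)C)C(C)C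
A2 | alternative 1 | 3-methoxy-2-methylcyclobut-2-en-1-one | COC1=C(C)C(=O)C1
A3 | alternative 1 | 2,2'-{[2,4,6-tris(benzyloxy)-1,3-phenylene]bis(methylene)}bis[5-methoxy-4-methyl-3-(triisopropylsilyloxy)phenol] | c1(OCc2ccccc2)cc(OCc2ccccc2)c(Cc2c(O[Si](C(C)C)(C(C)C)C(C)C)c(C)c(OC)cc2O)c(OCc2ccccc2)c1Cc1c(O[Si](C(C)C)(C(C)C)C(C)C)c(C)c(OC)cc1O
A4 | alternative 2 | methyl 2,4-bis{[2,6-bis(benzyloxy)-4-methoxy-3-methylphenyl]methyl}-3,5,7-trioxodecanoate (mixture of diastereomers and enol forms) | COC(=O)C(Cc1c(OCc2ccccc2)c(C)c(OC)cc1OCc1ccccc1)C(=O)C(Cc1c(OCc2ccccc2)c(C)c(OC)cc1OCc1ccccc1)C(=O)CC(=O)CCC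
A5 | alternative 2 | 1-(3,5-bis{[2,6-bis(benzyloxy)-4-methoxy-3-methylphenyl]methyl}-2,4,6-trihydroxyphenyl)butan-1-one | CCCC(=O)c1c(O)c(Cc2c(OCc3ccccc3)c(C)c(OC)cc2OCc2ccccc2)c(O)c(Cc2c(OCc3ccccc3)c(C)c(OC)cc2OCc2ccccc2)c1O
A6 | alternative 3 | 1,3,5-tris(benzyloxy)-2,4-bis{[2-(benzyloxy)-6-(tert-butyldimethylsilyloxy)-5-methylcyclohexa-1,5-dien-1-yl]methyl}benzene | c1(OCc2ccccc2)cc(OCc2ccccc2)c(CC2=C(OCc3ccccc3)CCC(C)=C2O[Si](C)(C)C(C)(C)C)c(OCc2ccccc2)c1CC1=C(OCc2ccccc2)CCC(C)=C1O[Si](C)(C)C(C)(C)C
A7 | alternative 3 | 1-methoxyhex-1-yn-3-one | CCCC(=O)C#COC
A8 | alternative 3 | pentabenzyl ether of Agrimol C lacking the ring A butanoyl group, C2' and C2'' hydroxyls free | c1(OCc2ccccc2)cc(OCc2ccccc2)c(Cc2c(O)c(C)c(OC)c(C(=O)CCC)c2OCc2ccccc2)c(OCc2ccccc2)c1Cc1c(O)c(C)c(OC)c(C(=O)CCC)c1OCc1ccccc1
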